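Monday's, Friday's and Thursday's flasks take the same charges and differ in what goes in slowly.

    starting material + partner → target (k1 = 6.6 M⁻¹ h⁻¹)
    second substrate + partner → second product (k2 = 1.3 M⁻¹ h⁻¹)
    third substrate + partner → third product (k3 = 4.4 M⁻¹ h⁻¹)
    partner + target → over-reaction product (k4 = 6.7 M⁻¹ h⁻¹)
    2 third substrate → self-condensation product (k5 = 4.7 M⁻¹ h⁻¹)
    gas ⇌ partner, rate k6*(csat - [partner]) (k6 = 3.9 h⁻¹, csat = 2.5 mM)

the same everywhere: second substrate 0.500 equiv; gas 2.5 mM (held); time 20 d
- Monday's: starting material 28 mM (fed, over 15 d); third substrate 2.00 equiv; all else is in the flask from the start; the feed brings no volume worth counting
- Friday's: starting material 28 mM; third substrate 2.00 equiv; everything together at the start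
- Thursday's: starting material 28 mM; third substrate 2.00 equiv (fed, over 15 d); all else is in the flask from the start; the feed brings no volume worth counting

- for a step with 2 of a species take k times the square, and two of it per event
- at the start none of partner is dissolved
- run time (Monday's): 20 d

1. the flask that comes out highest in amount of target, in percent of the starting material charged, or "all alike" when all lie within 1.5 percentage points (Monday's / Friday's / Thursday's / all alike)
2. target at the end, in percent of the starting material charged, Monday's
3. target at the end, in percent of the starting material charged, Friday's
4. target at the end, in percent of the starting material charged, Thursday's

You have to choose which recipe to run next, so start with what the flask ends as. The gas refills the partner at 3.9 h⁻¹, faster than the starting material, second substrate and third substrate together at their full charges can take it, at 0.449 h⁻¹, so I reckon the partner stays near 2.5 mM. Each step with the partner then behaves as a pseudo-first-order decay, and target made in the flask keeps turning into over-reaction product.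

What matters is how fast that goes. The constant of the over-reaction step times the held partner is 0.0168 h⁻¹, which gives the half-life of target under held partner, 1.72 d. Target forms at about the same pace, so I give both steps one constant and call x the elapsed time multiplied by it.

In Friday's flask, target is then x times e to the minus x of the charge, and at the end that is 0.259%. I expect about the same in Thursday's flask, because the partner is refilled faster than the third substrate takes it.

In Monday's flask, starting material and target each level off near 16.6% of the charge during the feed. The feed then stops 5.00 d before the end, and that level is multiplied by one plus x, times e to the minus x, with x now counted from the end of the feed, which is 0.402. That gives 6.69%, so I would run Monday's recipe.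

The forecast also names Monday's, with 6.9% (range 6.5% to 7.3%), 0.3% for Friday's and 0.31% for Thursday's, on the grounds that in Monday's flask "recently made target is still present". My figures for Monday's and Friday's lie lower.

The simulation puts Monday's first, with 6.91% of target against 0.303% in Friday's and 0.307% in Thursday's. In Monday's flask the half-life of target by the over-reaction step reads 1.7 d at 20.0 d, short against the run time of 20 d. My 1.72 d fits 11.6 times into Friday's run but 2.91 times into the stretch after Monday's feed, and at the end over-reaction product stands at 99.7% in Friday's flask and 90.7% in Monday's.

The rate constants were chosen freely; what happens was integrated by code.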